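**Retrosynthetic overview**

- Ring B is numbered B1 (carries the CH2 bridge to ring A), B2 (O), B3 (quaternary CMe2), B4 (O), B5 (acetyl), B6 (O). The plan rests on this ring: a 6,6-dimethylcyclohexadienone with oxygen on the alternate carbons B2, B4 and B6, the bridge on B1, and a quaternary B3 that cannot aromatise.
- End game: the two O-benzyl groups on ring A go by hydrogenolysis, the B5 acetyl by O-to-C acyl shift, and the B4/B6 enol methyl ethers by acid hydrolysis, leading back to a 3,5-dimethoxy-6,6-dimethylcyclohexa-2,4-dienone.
- Key disconnection of ring B (the only ring formed) at B1–B2, B5–B6 and B2–B3: 3-methoxy-4,4-dimethylcyclobutenone (B2, B5, B4, B3) plus the ring A propargylic methoxyalkyne (B6, B1).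
- The alkyne comes from Negishi coupling of methoxyethynylzinc with the ring A benzylic bromide (benzylation, formylation, reduction and bromination of 2,6-dihydroxy-4-methoxyacetophenone). The cyclobutenone comes from methoxyethyne and dimethylketene.

Key step: step 8

Assumption: the target is an enolised β-triketone and is treated as one compound with its tautomers (21, 23 and 24 are drawn in the tautomer of the given SMILES); methoxyethyne is not a stock chemical and is made in step 1.

**Step 1**
Reactants: 1 chloroacetaldehyde dimethyl acetal (2-chloro-1,1-dimethoxyethane)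
Product: 3 methoxyethyne, via sodium methoxyacetylide 2 (not isolated)
Conditions: NaNH2 (3 equiv), liquid NH3, −33 °C; then sat. aq. NH4Cl, −60 to 0 °C; distilled into a −78 °C trap and kept as a cold THF solution
Reagents that add atoms: none
Why: Sodium amide effects twofold β-elimination (methanol, then HCl) and deprotonation to the sodium acetylide, which the quench protonates; this is the standard amide-base route from α-chloroacetals to alkoxyacetylenes.

**Step 2**
Reactants: 3 methoxyethyne, 4 isobutyryl chloride
Product: 6 3-methoxy-4,4-dimethylcyclobut-2-en-1-one, via dimethylketene 5 (not isolated)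
Conditions: Et3N (1.2 equiv), 3 (1.5–2 equiv), Et2O, 0 °C to rt, closed vessel
Reagents that add atoms: none
Why: Dehydrochlorination gives dimethylketene, which is captured in a thermal ketene–alkyne [2+2] cycloaddition; the ketene carbonyl carbon bonds to the unsubstituted, nucleophilic alkyne carbon, so OMe ends on C3 and CMe2 on C4.

**Step 3**
Reactants: 7 1-(2,6-dihydroxy-4-methoxyphenyl)ethanone, 8 benzyl bromide
Product: 9 1-[2,6-bis(benzyloxy)-4-methoxyphenyl]ethanone
Conditions: BnBr (2.5 equiv), K2CO3 (3 equiv), DMF, 70 °C
Reagents that add atoms: benzyl bromide (8), BrCc1ccccc1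
Why: Williamson etherification of both chelated phenols in warm DMF; the benzyl ethers mask OH groups that would otherwise add to the ketenes of step 8 and be acetylated in step 10.

**Step 4**
Reactants: 9 1-[2,6-bis(benzyloxy)-4-methoxyphenyl]ethanone
Product: 11 3-acetyl-2,4-bis(benzyloxy)-6-methoxybenzaldehyde, via aryl iminium chloride 10 (not isolated)
Conditions: POCl3 (1.5 equiv), DMF, 0 to 50 °C; then ice-water, rt
Reagents that add atoms: N,N-dimethylformamide, CN(C)C=O; water, O
Why: Vilsmeier–Haack formylation at the only kind of free ring position (C3 and C5 are equivalent), activated by three alkoxy groups, while the acetyl group, twisted out of plane by its two ortho substituents, deactivates little and reacts slowly at its own methyl group.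

**Step 5**
Reactants: 11 3-acetyl-2,4-bis(benzyloxy)-6-methoxybenzaldehyde
Product: 12 1-[2,6-bis(benzyloxy)-3-(hydroxymethyl)-4-methoxyphenyl]ethanone
Conditions: NaBH4 (0.5 equiv), THF/MeOH, −10 °C
Reagents that add atoms: none
Why: Borohydride reduction, chemoselective for the aldehyde because the aryl methyl ketone is shielded by two ortho benzyloxy groups and is much slower with a limited hydride charge at low temperature.

**Step 6**
Reactants: 12 1-[2,6-bis(benzyloxy)-3-(hydroxymethyl)-4-methoxyphenyl]ethanone
Product: 13 1-[2,6-bis(benzyloxy)-3-(bromomethyl)-4-methoxyphenyl]ethanone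
Conditions: PBr3 (0.4 equiv), CH2Cl2, 0 °C; cold aq. NaHCO3 wash; used at once without chromatography
Reagents that add atoms: phosphorus tribromide, BrP(Br)Br
Why: Alcohol-to-bromide exchange through the bromophosphite; the product is an electron-rich benzylic bromide and is therefore kept cold and not stored.

**Step 7**
Reactants: 13 1-[2,6-bis(benzyloxy)-3-(bromomethyl)-4-methoxyphenyl]ethanone, 3 methoxyethyne
Product: 16 1-[2,6-bis(benzyloxy)-4-methoxy-3-(3-methoxyprop-2-yn-1-yl)phenyl]ethanone, via lithium methoxyacetylide 14 (not isolated), via chloro(methoxyethynyl)zinc 15 (not isolated)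
Conditions: 3 (1.6 equiv), n-BuLi (1.5 equiv), THF, −78 °C; ZnCl2 (1.6 equiv), −78 to 0 °C; then 13, PdCl2(DPEphos) (5 mol %), THF, 0 °C to rt
Reagents that add atoms: none
Why: Negishi coupling in which zerovalent palladium inserts into the benzylic C–Br bond, the alkynylzinc transmetalates and sp–sp3 reductive elimination gives the 1-aryl-2-alkyne; the organozinc is too mild to add to or enolise the hindered acetyl group, and the wide-bite-angle diphosphine should hold back homocoupling.

**Step 8**
Reactants: 16 1-[2,6-bis(benzyloxy)-4-methoxy-3-(3-methoxyprop-2-yn-1-yl)phenyl]ethanone, 6 3-methoxy-4,4-dimethylcyclobut-2-en-1-one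
Product: 20 2-[[3-acetyl-2,4-bis(benzyloxy)-6-methoxyphenyl]methyl]-3,5-dimethoxy-6,6-dimethylcyclohexa-2,4-dien-1-one, via vinylketene 17 (not isolated), via vinylcyclobutenone 18 (not isolated), via dienylketene 19 (not isolated)
Conditions: 6 (2.5 equiv), toluene (0.5 M in 16), degassed, sealed tube, 120–140 °C
Reagents that add atoms: none
Why: Heating opens the strained cyclobutenone 6 by 4π electrocyclic cleavage of its C1–C4 bond to vinylketene 17, whose ketene C=C adds the alkynyl ether in a [2+2] cycloaddition (B2–B1 and B5–B6 bonds) to give racemic 4-vinylcyclobutenone 18; a second 4π opening gives dienylketene 19, and a thermal 6π electrocyclisation joins the ketene carbon B2 to the CMe2 terminus B3. This is the cyclobutenone–alkynyl ether annulation (Danheiser annulation) run on a 4,4-disubstituted cyclobutenone, where the quaternary B3 blocks tautomerisation and the cascade stops at the cyclohexa-2,4-dienone; the 3-methoxy group widens the usual substituent range and is expected to raise the opening temperature, because the vinylogous ester stabilisation of 6 is lost in 17. Ring B closes by disrotatory 6π electrocyclisation of the dienylketene isomer whose ketene and isobutenyl arms are cis on the central C=C, and the other isomer can return to 18 because the 4π step is reversible. No stereocentre remains in 20, the single centre of 18 being destroyed in the second opening. The step needs one regiochemistry in the [2+2], ketene carbonyl carbon to the alkyne carbon remote from oxygen, and the donor polarisation of the MeO–C≡C unit supplies it, so OMe lands on B6 and the bridge on B1. The methyl ynol ether has no β-hydrogen and cannot lose an alkene by retro-ene fragmentation at this temperature, and an excess of 6 in concentrated solution favours bimolecular capture of 17 over its [1,5]-hydrogen shift.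

**Step 9**
Reactants: 20 2-[[3-acetyl-2,4-bis(benzyloxy)-6-methoxyphenyl]methyl]-3,5-dimethoxy-6,6-dimethylcyclohexa-2,4-dien-1-one
Product: 21 2-[[3-acetyl-2,4-bis(benzyloxy)-6-methoxyphenyl]methyl]-3,5-dihydroxy-4,4-dimethylcyclohexa-2,5-dien-1-one
Conditions: 2 M aq. HCl, THF, 50 °C
Reagents that add atoms: water, O
Why: Acid hydrolysis of two vinylogous methyl esters (B6–OMe is β to the B2 carbonyl, and B4–OMe then becomes β to the B6 carbonyl) by C-protonation, hydration and loss of methanol; benzyl ethers, the aryl methyl ether and the aryl ketone are inert to dilute acid.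

**Step 10**
Reactants: 21 2-[[3-acetyl-2,4-bis(benzyloxy)-6-methoxyphenyl]methyl]-3,5-dihydroxy-4,4-dimethylcyclohexa-2,5-dien-1-one
Product: 23 2-acetyl-6-[[3-acetyl-2,4-bis(benzyloxy)-6-methoxyphenyl]methyl]-3,5-dihydroxy-4,4-dimethylcyclohexa-2,5-dien-1-one, via enol acetate 22 (not isolated)
Conditions: Ac2O (1.1 equiv), Et3N (2 equiv), CH2Cl2, 0 °C; then DMAP (0.3 equiv), rt; 1 M aq. HCl work-up
Reagents that add atoms: acetic anhydride, CC(=O)OC(C)=O
Why: O-Acetylation of the enolised trione followed by DMAP-mediated O-to-C acyl migration (the enol ester to β-triketone rearrangement of cyclic 1,3-diones), driven to B5, the only unsubstituted ring carbon between two carbonyl groups, by formation of the acidic, hydrogen-bonded 2-acyl-1,3-dione; ring A has no free OH.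

**Step 11**
Reactants: 23 2-acetyl-6-[[3-acetyl-2,4-bis(benzyloxy)-6-methoxyphenyl]methyl]-3,5-dihydroxy-4,4-dimethylcyclohexa-2,5-dien-1-one
Product: 24 2-acetyl-6-[(3-acetyl-2,4-dihydroxy-6-methoxyphenyl)methyl]-3,5-dihydroxy-4,4-dimethylcyclohexa-2,5-dien-1-one (target)
Conditions: H2 (1 atm), 10% Pd/C, EtOAc, rt
Reagents that add atoms: none
Why: Catalytic hydrogenolysis of the two benzyl aryl ethers under neutral conditions; the enolised triketone, the chelated aryl ketone and the CH2 bridge should not be reduced at 1 atm and rt, and the absence of base avoids scrambling of the methylene bridge.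

**Compound list**

1 | chloroacetaldehyde dimethyl acetal (2-chloro-1,1-dimethoxyethane) | COC(CCl)OC | starting material
2 | sodium methoxyacetylide | [Na+].[C-]#COC | intermediate (not isolated)
3 | methoxyethyne | C#COC | intermediate
4 | isobutyryl chloride | CC(C)C(Cl)=O | starting material
5 | dimethylketene | CC(C)=C=O | intermediate (not isolated)
6 | 3-methoxy-4,4-dimethylcyclobut-2-en-1-one | COC1=CC(=O)C1(C)C | intermediate
7 | 1-(2,6-dihydroxy-4-methoxyphenyl)ethanone | COc1cc(O)c(C(C)=O)c(O)c1 | starting material
8 | benzyl bromide | BrCc1ccccc1 | starting material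
9 | 1-[2,6-bis(benzyloxy)-4-methoxyphenyl]ethanone | COc1cc(OCc2ccccc2)c(C(C)=O)c(OCc2ccccc2)c1 | intermediate
10 | N-[[3-acetyl-2,4-bis(benzyloxy)-6-methoxyphenyl]methylidene]-N-methylmethanaminium chloride (aryl iminium chloride) | C[N+](C)=Cc1c(OC)cc(OCc2ccccc2)c(C(C)=O)c1OCc1ccccc1.[Cl-] | intermediate (not isolated)
11 | 3-acetyl-2,4-bis(benzyloxy)-6-methoxybenzaldehyde | COc1cc(OCc2ccccc2)c(C(C)=O)c(OCc2ccccc2)c1C=O | intermediate
12 | 1-[2,6-bis(benzyloxy)-3-(hydroxymethyl)-4-methoxyphenyl]ethanone | COc1cc(OCc2ccccc2)c(C(C)=O)c(OCc2ccccc2)c1CO | intermediate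
13 | 1-[2,6-bis(benzyloxy)-3-(bromomethyl)-4-methoxyphenyl]ethanone | COc1cc(OCc2ccccc2)c(C(C)=O)c(OCc2ccccc2)c1CBr | intermediate
14 | lithium methoxyacetylide | [Li+].[C-]#COC | intermediate (not isolated)
15 | chloro(methoxyethynyl)zinc | COC#C[Zn]Cl | intermediate (not isolated)
16 | 1-[2,6-bis(benzyloxy)-4-methoxy-3-(3-methoxyprop-2-yn-1-yl)phenyl]ethanone | COC#CCc1c(OC)cc(OCc2ccccc2)c(C(C)=O)c1OCc1ccccc1 | intermediate
17 | 3-methoxy-4-methylpenta-1,3-dien-1-one (vinylketene) | COC(C=C=O)=C(C)C | intermediate (not isolated)
18 | 2-[[3-acetyl-2,4-bis(benzyloxy)-6-methoxyphenyl]methyl]-3-methoxy-4-(1-methoxy-2-methylprop-1-en-1-yl)cyclobut-2-en-1-one, racemic (vinylcyclobutenone) | COC1=C(Cc2c(OC)cc(OCc3ccccc3)c(C(C)=O)c2OCc2ccccc2)C(=O)C1C(OC)=C(C)C | intermediate (not isolated)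
19 | (3E)-2-[[3-acetyl-2,4-bis(benzyloxy)-6-methoxyphenyl]methyl]-3,5-dimethoxy-6-methylhepta-1,3,5-trien-1-one (dienylketene) | O=C=C(Cc1c(OC)cc(OCc2ccccc2)c(C(C)=O)c1OCc1ccccc1)/C(OC)=C\C(OC)=C(C)C | intermediate (not isolated)
20 | 2-[[3-acetyl-2,4-bis(benzyloxy)-6-methoxyphenyl]methyl]-3,5-dimethoxy-6,6-dimethylcyclohexa-2,4-dien-1-one | COC1=CC(OC)=C(Cc2c(OC)cc(OCc3ccccc3)c(C(C)=O)c2OCc2ccccc2)C(=O)C1(C)C | intermediate
21 | 2-[[3-acetyl-2,4-bis(benzyloxy)-6-methoxyphenyl]methyl]-3,5-dihydroxy-4,4-dimethylcyclohexa-2,5-dien-1-one | CC1(C)C(O)=CC(=O)C(Cc2c(OC)cc(OCc3ccccc3)c(C(C)=O)c2OCc2ccccc2)=C1O | intermediate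
22 | 4-[[3-acetyl-2,4-bis(benzyloxy)-6-methoxyphenyl]methyl]-5-hydroxy-6,6-dimethyl-3-oxocyclohexa-1,4-dien-1-yl acetate (B4 O-acetate shown; the other O-acetates converge on 23) | CC(=O)OC1=CC(=O)C(Cc2c(OC)cc(OCc3ccccc3)c(C(C)=O)c2OCc2ccccc2)=C(O)C1(C)C | intermediate (not isolated)
23 | 2-acetyl-6-[[3-acetyl-2,4-bis(benzyloxy)-6-methoxyphenyl]methyl]-3,5-dihydroxy-4,4-dimethylcyclohexa-2,5-dien-1-one | CC(=O)C1=C(O)C(C)(C)C(O)=C(Cc2c(OC)cc(OCc3ccccc3)c(C(C)=O)c2OCc2ccccc2)C1=O | intermediate
24 | 2-acetyl-6-[(3-acetyl-2,4-dihydroxy-6-methoxyphenyl)methyl]-3,5-dihydroxy-4,4-dimethylcyclohexa-2,5-dien-1-one | COc1cc(O)c(C(C)=O)c(O)c1CC1=C(O)C(C)(C)C(O)=C(C(C)=O)C1=O | target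

**Step count**

Total: 11 steps. Longest linear sequence: 9 steps (7 to 24 through steps 3, 4, 5, 6, 7, 8, 9, 10 and 11).

**Steps most likely to fail**

1. Step 8. The vinylogous ester stabilisation of 6 may slow the electrocyclic opening so far that the required temperature lets vinylketene 17 isomerise by [1,5]-hydrogen shift from a Z-methyl group, or dimerise, faster than the alkyne captures it; the propargylic alkyne may also isomerise to an allenyl ether. Fallback, setting out from 13 and coming back at 23: commercial 2,4,6-trihydroxyacetophenone is twice C-methylated at one ring carbon (MeI, NaOMe, MeOH), a known dearomatising alkylation of acylphloroglucinols, to give 2-acetyl-3,5-dihydroxy-4,4-dimethylcyclohexa-2,5-dien-1-one (acetylfilicinic acid) F1. The sodium salt of F1 is then alkylated at its single unsubstituted ring carbon by bromide 13 (NaOMe, MeOH, 0 °C), which gives 23 directly, and step 11 follows.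

2. Step 7. The very electron-rich benzylic bromide may ionise and alkylate the free ring position of a second molecule, the palladium cycle may give bibenzyl and diyne by homocoupling, or the product may isomerise from propargyl to allenyl. Fallback, setting out from 12 and coming back at 21: methoxyethyne 3 is itself heated with cyclobutenone 6 (toluene, sealed tube) to give 3,5-dimethoxy-6,6-dimethylcyclohexa-2,4-dien-1-one F2, and aqueous acid converts this into 3,5-dihydroxy-4,4-dimethylcyclohexa-2,5-dien-1-one (filicinic acid) F3. Alcohol 12 is then ionised by a catalytic acid (TsOH or Bi(OTf)3, MeNO2, rt) and the benzylic cation is captured at carbon by F3 taken in excess, a known acid-catalysed benzylation of 1,3-dicarbonyl compounds by electron-rich benzylic alcohols. This gives 21 without the bromide or the cross-coupling.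

3. Step 2. Dehydrochlorination of the branched acid chloride is slow, so ketene dimerisation or acylation of the ketene by unreacted acid chloride may outrun the cycloaddition with the volatile alkyne. Fallback, setting out from 4 and coming back at 6: dimethylketene 5, made from 4 as before, is trapped by commercial 1,1-dimethoxyethene in a ketene–ketene acetal [2+2] cycloaddition to give 3,3-dimethoxy-2,2-dimethylcyclobutan-1-one F4. Loss of methanol (cat. TsOH, warm, or on distillation) then gives 6, and methoxyethyne is needed only for step 7.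

**Further compounds**

F1 | step 8 | 2-acetyl-3,5-dihydroxy-4,4-dimethylcyclohexa-2,5-dien-1-one (acetylfilicinic acid) | CC(=O)C1=C(O)C(C)(C)C(O)=CC1=O
F2 | step 7 | 3,5-dimethoxy-6,6-dimethylcyclohexa-2,4-dien-1-one | COC1=CC(OC)=CC(=O)C1(C)C
F3 | step 7 | 3,5-dihydroxy-4,4-dimethylcyclohexa-2,5-dien-1-one (filicinic acid) | CC1(C)C(O)=CC(=O)C=C1O
F4 | step 2 | 3,3-dimethoxy-2,2-dimethylcyclobutan-1-one | COC1(OC)CC(=O)C1(C)C
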